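- Take the constants that the gamma run can show, a capped rate V of product formation (zero order) and a ceiling on the yield, and hold them against the flasks below.

| flask | substrate | remark | time |
|---|---|---|---|
| gamma | 0.17 M | run made earlier |  |
| Thursday's | 2.0 M |  | 10 h |
| Wednesday's | 1.2 M |  | 10 h |
| Friday's | 0.80 M |  | 10 h |
| Monday's | 0.30 M |  | 10 h |
| Saturday's | 0.40 M |  | 10 h |

gamma run (percent of the substrate charged)

| time / h | product / % |
|---|---|
| 2.00 | 52 |
| 4.00 | 93 |
| 6.00 | 95 |
| 8.00 | 96 |
| 10.0 | 94 |

(standard deviation of a reading: 1.5 percentage points)

- the numbers in the tables scatter with a standard deviation of 1.5 percentage points

- the flasks put in order of amount of product, in percent of the substrate charged, best first, at 10 h (Thursday's / Wednesday's / Friday's / Monday's / Saturday's)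
- the amount of product, in percent of the substrate charged of the flask you put first, at 10 h
- the amount of product, in percent of the substrate charged of the flask you put last, at 10 h

- Test first order first, since it is the generous upper bound in which a large charge keeps gamma's fraction: a rate proportional to substrate that gave 52 % at 2.00 h gives 77.0 % at 4.00 h, yet the gamma run read 93 %, so drop that bound and cap the rate.
- Take V, on the zero-order reading that the rate stood at the cap from the start, as the mean rate up to the first reading, 0.0442 M/h, for the high end, and as the mean rate up to the second, 0.0395 M/h, for the low end, which undercounts if the gamma run stopped before that reading; a mean rate cannot exceed a cap, so the high end is an upper bound on V under that zero-order reading and not otherwise.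
- Multiply by 10 h to get the reach R, between 0.395 M and 0.442 M, meaning the charge that the capped rate can turn into product in the time allowed.
- Work in powers of ten: above R the yield is R over the charge and loses one decade per decade of charge, which puts Thursday's 0.656 to 0.704 decades under full conversion, so 19.8 % to 22.1 %.
- Place Monday's, whose charge lies below R, at the ceiling of the late gamma readings, 94 % to 96 %, and rank the flasks by rising charge, with Saturday's second because its charge sits inside the bracket on R.
- Set the forecast beside this: Monday's > Saturday's > Friday's > Wednesday's > Thursday's, with 95 % for the first flask and 22 % for the last, on the judgement that “zero order is the simplest reading”; both numbers fall inside the bracket.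
- Read the flasks: they give Monday's > Saturday's > Friday's > Wednesday's > Thursday's, with 93.6 % for Monday's, just under its bracket, and 24.7 % for Thursday's, above its bracket.

    substrate ⇌ dormant form (K = 1.40, k = 6.92 × 10⁻⁶ /s)
    substrate → product, rate k2*[substrate]/(1 + ([substrate]/sat2)) (11.5 mM, k = 0.00120 /s)

- Note that Thursday's made 0.493 M of product, more than the reach of 0.442 M, and that it stands at 24.7 % because of the levelling-off of the rate with substrate together with the time allowed: without the levelling-off the same flask gives 99.5 %, and left until 100 h it gives 93.1 %. Scale R to the second flask, Monday's charge read at 2.5 h: the reach predicts 36.8 % of that charge, and the flask holds 39.4 % of product.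

(All runs come from a simulation on assumed constants, noise included.)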